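The chair opened with two earlier runs and two new recipes on the table.

| setting | birch | larch | blue | violet |
|---|---|---|---|---|
| J | 0.010 M | 0.010 M | 0.010 M | 0.010 M |
| G | 0.37 equiv | 0.96 equiv | 0.450 equiv | 1.80 equiv |
| Z | 0.66 mol% | 0.66 mol% | 0.66 mol% | 0.66 mol% |
| remark | run made earlier | run made earlier |  |  |
| time |  |  | 20 min | 5.0 min |

| run | time / min | D / % |
|---|---|---|
| birch | 0.417 | 1.0 |
| birch | 0.833 | 1.8 |
| birch | 1.33 | 2.5 |
| birch | 2.50 | 7.0 |
| birch | 5.00 | 10.8 |
| larch | 0.417 | 3.3 |
| larch | 1.33 | 7.0 |
| larch | 2.50 | 13.5 |
| larch | 4.00 | 19.8 |
| larch | 5.00 | 23.3 |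

(readings scatter by 0.5 percentage points)

- the numbers in the tables scatter with a standard deviation of 0.5 percentage points
- on the list of suspects stand: Q <-> Z + D; L <-> Q; J + E -> L; X -> E; G + Z -> X

- the flask that ends with the higher amount of D, in percent of the J charged, or "neither" when 2 percentage points or less lies between them (blue / violet / neither)
- final D, as a percentage of the J charged, in blue
- final D, as a percentage of the J charged, in violet

The first speaker asked the meeting to multiply the equivalents of G by the minutes run. Blue gets 9.00 min. She called this product the dose, and violet gets 9.00 min, the same figure. She then tested it on the readings. Larch read 3.3% at dose 0.400 min, 7.0% at dose 1.28 min and 13.5% at dose 2.40 min. Birch read 10.8% at dose 1.85 min, which falls between the last two. So she read D as following roughly one curve in the dose.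

The second speaker treated G use as a correction, taking one G per D. In blue, G is the limiting reagent. At larch's last reading of 23.3%, blue would keep 48.2% of its G and violet 87.1%. So this speaker held that the dose overstates blue.

The third speaker noted that violet's G lies beyond the runs, which could lower violet instead. The chair saw one correction against each flask and, with equal doses, expected no clear difference.

The forecast differed. It named violet, with blue at 29% (25% to 34%) and violet at 38% (31% to 46%). It shaded violet down, noting that “another step may start to limit the rate”.

    Q ⇌ Z + D (K = 0.00580 M, k = 1.27 s⁻¹)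
    L ⇌ Q (K = 1.90, k = 6.69 s⁻¹)
    J + E → L (k = 146 M⁻¹ s⁻¹)
    X → E (k = 1.39 s⁻¹)
    G + Z → X (k = 28.6 M⁻¹ s⁻¹)

Blue and violet gave 32.6% and 32.7%, so the answer is neither, at the shared dose of 9.00 min. In blue, G + Z → X ran while G fell to 26.9% of its charge by 20.0 min, with Z at 50.9% of the catalyst. In violet the same step ran with 81.6% of G left at 5.00 min, while X and E together held 23.2% of the catalyst and Z 31.6%. Violet read at 1.33 min has dose 2.40 min, matching larch at 2.50 min, yet its D is 10.2% against larch's reading of 13.5%.

Readings and results were generated by integration on assumed constants; noise was put on by code.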